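Set Sunday's run beside Wednesday's at 1.33 min. Wednesday's flask held twice the catalyst and had made product at 1.36 mM min⁻¹, against 0.662 mM min⁻¹ in Sunday's, so twice as fast. Yet starting material stood at 57.6 % in Wednesday's and 60.8 % in Sunday's. How can the two go together?

| flask | starting material | partner | protic impurity | free catalyst | remark | time |
|---|---|---|---|---|---|---|
| Sunday's | 7.4 mM | 55 mM | 12 mM | 45 µM | run made earlier |  |
| Wednesday's | 11 mM | 55 mM | 12 mM | 90 µM | run made earlier |  |
| maple | 11 mM | 55.0 mM | 12.0 mM | 45 µM |  | 20 min |
| oak | 11 mM | 55.0 mM | 20.0 mM | 45 µM |  | 20 min |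
| larch | 11 mM | 55.0 mM | 40.0 mM | 45 µM |  | 20 min |

| run | time / min | product / % | starting material / % |
|---|---|---|---|
| Sunday's | 0.667 | 6.2 | 78.3 |
| Sunday's | 1.33 | 11.9 | 60.8 |
| Sunday's | 2.00 | 17.7 | 49.2 |
| Sunday's | 2.50 | 19.6 | 40.6 |
| Sunday's | 3.00 | 21.4 | 34.3 |
| Sunday's | 4.00 | 27.9 | 26.1 |
| Wednesday's | 0.250 | 2.7 | 89.0 |
| Wednesday's | 0.833 | 9.5 | 70.7 |
| Wednesday's | 1.33 | 16.4 | 57.6 |
| Wednesday's | 2.00 | 23.4 | 42.6 |
| Wednesday's | 3.00 | 34.8 | 28.2 |
| Wednesday's | 4.00 | 40.8 | 14.4 |

(standard deviation of a reading: 1 percentage point)

1. [product] at the end for maple, oak, larch, in this order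
2. how the row runs (hardly changes / falls all the way / rises all the way / rises, then falls / falls, then rises)

- what was read earlier has a scatter of 1 percentage point, one standard deviation
- "hardly changes" means that all values lie within two and a half points (for a concentration: within two and a half percent of the largest)
- no earlier run changes the charge of protic impurity; that part of a forecast is a guess

Count what is neither starting material nor product, and divide its flow by the mean fraction of starting material left. This pseudo-first-order constant comes to 0.255 min⁻¹ on Sunday and 0.248 min⁻¹ on Wednesday. The catalyst differs between them, so you can read this loss as needing none. Product behaves differently. Per catalyst it runs at 14.7 min⁻¹ and 15.1 min⁻¹, although the charges were 7.4 mM and 11 mM. So take it as a steady flow, set by the catalyst.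

Now guess, since no run varied it, that the loss scales with [protic impurity], which, at one impurity per starting material lost, averaged 10.6 mM over Wednesday's stretch. Define the crossover level as the [starting material] at which loss and product flow are equal. In maple it is 2.41 mM, and it shrinks in inverse proportion to the impurity charge. Summing the product's share on the way down, with the impurity held at its charge, gives product as the crossover times ln(one plus charge over crossover). That yields 4.13 mM for maple, 3.11 mM for oak and 2.01 mM for larch.

The forecast, lower than this for oak and larch, gave 4.2 mM, 2.7 mM and 1.4 mM, a row that falls all the way, in its words: “The row falls throughout”. The flasks give 4.51 mM, 3.03 mM and 1.63 mM: falls all the way.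

    starting material + free catalyst ⇌ catalyst intermediate A (K = 2600 M⁻¹, k = 150 M⁻¹ s⁻¹)
    partner + catalyst intermediate A ⇌ catalyst intermediate B (K = 21.0 M⁻¹, k = 42.0 M⁻¹ s⁻¹)
    catalyst intermediate B → free catalyst + product (k = 0.720 s⁻¹)
    starting material + protic impurity → quenched substrate (k = 0.380 M⁻¹ s⁻¹)

Larch's crossover is 0.722 mM, far below the 11 mM of starting material charged, so by this reckoning the loss in larch starts at 15.2 times the catalyst's flow. Quenched substrate in larch ends at 85.2 % of the starting material charged. Its formation is the largest single effect on larch's product: with that step taken away, [product] at the end rises from 1.63 mM to 10.3 mM.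

The earlier runs and the new flask were computed with made-up constants; noise was put on by code.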